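Ada, who runs the flask, and Ben, who checks her sums, read the same two runs and disagree about what a flat line means.

| flask | solid substrate | partner | temperature | remark | time |
|---|---|---|---|---|---|
| delta | 0.26 M | 0.13 M | 5 °C | the very flask that is asked about, followed so far |  |
| gamma | 0.26 M | 0.13 M | −10 °C | run made earlier |  |
| flask | 0.26 M | 0.130 M | 5 °C |  | 20 h |

| run | time / h | target / % | solid substrate / % |
|---|---|---|---|
| delta | 3.00 | 10.3 | 22.3 |
| delta | 6.00 | 10.1 | 19.9 |
| delta | 10.0 | 10.2 | 20.6 |
| delta | 12.0 | 10.8 | 19.8 |
| delta | 15.0 | 9.8 | 20.8 |
| delta | 20.0 | 10.2 | 20.7 |
| gamma | 6.00 | 18.3 | 14.1 |
| gamma | 12.0 | 22.1 | 8.7 |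
| gamma | 20.0 | 22.9 | 7.7 |
| gamma | 25.0 | 23.2 | 8.2 |
| gamma | 30.0 | 23.1 | 7.4 |
| gamma | 40.0 | 23.2 | 8.0 |

(readings scatter by 0.3 percentage points)

- blue: at 20 h add partner, 100 % of the amount charged, then wait 6.0 h
- grey: change nothing and wait 6.0 h more
- ochre: at 20 h raise the temperature by 20 K, then wait 6.0 h
- amber: at 20 h take out 90 % of the target then present, then wait 6.0 h

- solid substrate is a solid; its amount is given per volume of the solution
- target taken out counts as made
- at the start none of the solid substrate is in solution
- additions bring no volume worth counting

- target, in percent of the solid substrate first charged, at 20 h
- what to do for the largest gain in target; "none" if nothing gains more than 2 percentage points (blue / grey / ochre / amber / none)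
- target present, with what was taken out counted in, in percent of the solid substrate first charged, after blue
- target present, with what was taken out counted in, in percent of the solid substrate first charged, after amber

They agree on one thing. Target plus the solid reading stays at 30.9 % in the delta run and 31.2 % in the gamma run, so the rest of the charge stands dissolved in both.

Ada sees a balance, and hers is the forecast: “The delta run is flat from 3 h, so it is at equilibrium”. It gives 10.2 % for now. It gives 20.4 % after blue, and 17.5 % after amber, where target re-forms once some is taken out. It picks blue.

Ben counts turnovers instead. In his view each partner turns over once, into target or into something nobody has read, which makes partner the limiting reagent. A flat line then means the turnovers are over. His quantity for the delta run is 0.204: the partner share, the target made per partner charged, as a fraction of the partner charge. The gamma run, colder, reads 0.464, which is higher.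

For amber, Ben says no turnovers are waiting, so the total stays at 10.2 %, against Ada's 17.5 %. For blue, a fresh charge at the same share adds 10 percentage points, which lands on the forecast's number by a different road. He calls that a floor: the first charge met a flask with none of the solid dissolved, and the second meets one with the dissolved part already standing.

    solid substrate ⇌ starting material, rate k1*(cs1 - [starting material]) while solid is left; crystals form when [starting material] > cs1 (solubility = 0.180 M, k = 0.0220 min⁻¹)
    2 partner → side product (k = 0.0630 M⁻¹ min⁻¹, Ea = 71.0 kJ mol⁻¹)
    partner → decomposed reagent (k = 0.0140 min⁻¹, Ea = 91.0 kJ mol⁻¹)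
    starting material + partner → target (k = 0.0770 M⁻¹ min⁻¹, Ea = 60.0 kJ mol⁻¹)
    (constants at 5 °C)

The flask stands at 10.5 %, blue gives 29.1 % and amber 10.5 %, so Ben wins, and blue gains 19 points. In this flask free partner at 20.0 h is 0 % of its charge, while starting material holds at 69.2 % of the solid charge, the solubility 0.18 M: Ada's balance is right for the dissolving. Counted in Ben's quantity, the first charge gave 0.209 and the blue charge 0.373, above his floor.

On the neighbour at 30 °C, with the same charges, the delta share gives 10.2 % target, and the share was lower in the delta run than in the colder gamma run, so Ben's reckoning puts that neighbour below this figure. The computed neighbour gives 0.614 %, a share of 0.0123, which is lower than that figure.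

The data are simulated for an exercise; scatter was added.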